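**Assumption and convention (one line):** 2-bromo-3,3-diethoxyprop-1-ene (6) and chloroacetaldehyde (7, dried and distilled from the commercial aqueous solution) are taken as catalogue chemicals; atom labels C1–C15 follow elemane numbering (C10 quaternary carbon, C5 acrolein-bearing carbon, C6 carbinol, C7/C8 lactone ring carbons, C9 ester carbinol, C1/C2 oxirane, C14 methyl) and "up" means the ring face that carries C14.

## Retrosynthetic overview

1. Target ⇒ methacrylation of the 9-OH and acid unmasking of the 6-OTES / C3 diethyl acetal; 9-OH ⇒ Luche reduction of keto-lactone 18.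
2. cis-8,12-Lactone ⇒ enolate iodination and intramolecular carboxylate SN2 at C8 of keto acid 16; C12 acid ⇒ allylic oxidation of the carvone isopropenyl group.
3. C5–C4 and C10–C1 bonds plus the oxirane ⇒ hydroxyl-directed conjugate addition of an acrolein-acetal vinyl Grignard to trans-4-hydroxycarvone 5, aldol trapping with ClCH2CHO, ring closure.
4. C6–O bond ⇒ [2,3]-sigmatropic sulfoxide–sulfenate rearrangement of an α-phenylsulfinyl β,γ-enone made from (R)-carvone. This step relays the only purchased stereocentre (C7) to C6, which then controls C5, C10 and C1.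
5. Ring order: the cyclohexane is bought as (R)-carvone; the oxirane closes in step 3; the γ-lactone closes in step 7.

## Route

**Step 1**
Reactants: 1 (R)-(−)-carvone
Product: 2 (2R,5S)-2-methyl-2-(phenylsulfanyl)-5-(prop-1-en-2-yl)cyclohex-3-en-1-one
Conditions: KOt-Bu (1.05 equiv), t-BuOH–THF, 0 °C; then PhSO2SPh, −40 °C; used cold and at once
Reagents that add atoms: S-phenyl benzenethiosulfonate, O=S(=O)(Sc1ccccc1)c1ccccc1
Why: Deconjugative α-sulfenylation of the thermodynamic linear dienolate puts sulfur on C10 and the alkene at C5=C6; attack on the half-chair is expected anti to the pseudo-equatorial isopropenyl group, so PhS is trans to it.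

**Step 2**
Reactants: 2 (2R,5S)-2-methyl-2-(phenylsulfanyl)-5-(prop-1-en-2-yl)cyclohex-3-en-1-one
Product: 5 (4S,5R)-4-hydroxy-2-methyl-5-(prop-1-en-2-yl)cyclohex-2-en-1-one, via sulfoxide 3 (not isolated), via sulfenate ester 4 (not isolated)
Conditions: mCPBA (1.0 equiv), CH2Cl2, −78 °C; then Et2NH, MeOH, −78 °C → rt
Reagents that add atoms: mCPBA, OOC(=O)c1cccc(Cl)c1
Why: Mislow–Evans [2,3]-sigmatropic rearrangement: the suprafacial shift forms the C6–O bond on the face that carried sulfur (trans to the C7 isopropenyl) and restores the conjugated enone, and Et2NH cleaves the sulfenate.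

**Step 3**
Reactants: 5 (4S,5R)-4-hydroxy-2-methyl-5-(prop-1-en-2-yl)cyclohex-2-en-1-one; 6 2-bromo-3,3-diethoxyprop-1-ene; 7 chloroacetaldehyde
Product: 12 epoxy ketone 3-(3,3-diethoxyprop-1-en-2-yl)-4-hydroxy-2-methyl-2-[(2S)-oxiran-2-yl]-5-(prop-1-en-2-yl)cyclohexan-1-one (2-methyl / 3-alkenyl / 4-OH up; 2-oxiranyl / 5-isopropenyl down), via vinyllithium 8 (not isolated), via vinylmagnesium bromide 9 (not isolated), via magnesium enolate 10 (not isolated), via chlorohydrin 11 (not isolated)
Conditions: 6, t-BuLi (2 equiv), Et2O, −78 °C; MgBr2·OEt2; 5 (0.4 equiv relative to 9), THF, −78 → −30 °C; 7, −78 °C; aq NH4Cl; crude, K2CO3, MeOH, 0 °C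
Reagents that add atoms: none
Why: Alkoxide-directed (ligand-assisted) Grignard conjugate addition delivers the vinyl group to C5 syn to the C6 oxide and anti to the C7 isopropenyl; the magnesium enolate then undergoes a Zimmerman–Traxler aldol at C10 anti to the new C5 group (C14 cis to the enolate oxygen ends syn to the carbinol oxygen, giving 10R,1S), and the chlorohydrin closes to the oxirane by intramolecular Williamson displacement.

**Step 4**
Reactants: 12 epoxy ketone
Product: 13 triethylsilyl ether of 12 at O6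
Conditions: Et3SiCl, imidazole, DMAP (cat.), DMF, 0 °C → rt
Reagents that add atoms: chlorotriethylsilane, CC[Si](Cl)(CC)CC
Why: Silylation of the only free hydroxyl masks O6 so that O9 can be acylated selectively later; no stereocentre is touched.

**Step 5**
Reactants: 13 triethylsilyl ether
Product: 14 C12 allylic alcohol (the C7 isopropenyl methyl becomes CH2OH)
Conditions: SeO2 (0.5 equiv), t-BuOOH (decane solution, 3 equiv), CH2Cl2, 0 °C → rt
Reagents that add atoms: SeO2 (catalytic oxygen carrier), O=[Se]=O; tert-butyl hydroperoxide, CC(C)(C)OO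
Why: Sharpless–Riley allylic oxidation (ene reaction then [2,3] shift) attacks the only alkene that carries an allylic methyl, as in the oxidation of β-elemene; the acetal-bearing alkene has no methyl and is inductively deactivated.

**Step 6**
Reactants: 14 C12 allylic alcohol
Product: 16 keto acid (C7 substituent is now 1-carboxyvinyl), via aldehyde 15 (not isolated)
Conditions: TEMPO (0.1 equiv), NaClO2 (2 equiv), NaOCl (0.05 equiv), MeCN–NaH2PO4/Na2HPO4 buffer pH 6.7, 35 °C
Reagents that add atoms: NaClO2, [Na+].[O-]Cl=O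
Why: Oxoammonium/chlorite oxidation takes the primary allylic alcohol through the enal to the acrylic acid at near-neutral pH, which spares the acetal, silyl ether and oxirane.

**Step 7**
Reactants: 16 keto acid
Product: 18 keto lactone (cis-fused 8,12-olide, C9 ketone), via iodoketone 17 (not isolated)
Conditions: LiN(SiMe3)2 (2.2 equiv), THF, −78 °C; I2 (1.05 equiv), −78 → 0 °C
Reagents that add atoms: none
Why: The only enolisable position (C8) is iodinated anti to the C7 substituent and the carboxylate then displaces iodide by intramolecular SN2 with inversion, so O8 ends cis to C11; any cis-iodide is recycled by enolisation or iodide exchange because only the trans-iodide can cyclise.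

**Step 8**
Reactants: 18 keto lactone
Product: 19 C9 alcohol (OH down, cis to O8)
Conditions: NaBH4, CeCl3·7H2O, MeOH, −78 °C
Reagents that add atoms: none
Why: Luche 1,2-reduction leaves the α-methylene lactone alone; hydride attacks anti to the axial C8–O bond and to the C1 substituent (polar Felkin–Anh, axial attack), which places the new hydroxyl cis to O8.

**Step 9**
Reactants: 19 C9 alcohol
Product: 20 C9 methacrylate
Conditions: methacrylic anhydride, Et3N, DMAP (0.2 equiv), CH2Cl2, 0 °C → rt
Reagents that add atoms: methacrylic anhydride, CC(=C)C(=O)OC(=O)C(C)=C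
Why: DMAP-catalysed Steglich-type acylation of the only free hydroxyl; configuration at C9 is retained.

**Step 10**
Reactants: 20 C9 methacrylate
Product: 21 target CNP0124638.3
Conditions: AcOH–THF–H2O (3:1:1), rt
Reagents that add atoms: water, O
Why: Mild acid hydrolysis removes the triethylsilyl ether and the very labile α,β-unsaturated diethyl acetal in one operation, while the neopentyl terminal oxirane and both esters survive.

## Compound list

1 | (R)-(−)-carvone, (5R)-2-methyl-5-(prop-1-en-2-yl)cyclohex-2-en-1-one | O=C1C[C@H](C(C)=C)CC=C1C | starting material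
2 | (2R,5S)-2-methyl-2-(phenylsulfanyl)-5-(prop-1-en-2-yl)cyclohex-3-en-1-one (PhS trans to isopropenyl) | O=C1C[C@H](C(C)=C)C=C[C@]1(Sc2ccccc2)C | intermediate
3 | S-oxide of 2 (mixture at sulfur) | O=C1C[C@H](C(C)=C)C=C[C@]1(S(=O)c2ccccc2)C | intermediate
4 | (4S,5R)-2-methyl-4-[(phenylsulfanyl)oxy]-5-(prop-1-en-2-yl)cyclohex-2-en-1-one | O=C1C[C@H](C(C)=C)[C@@H](OSc2ccccc2)C=C1C | intermediate
5 | (4S,5R)-4-hydroxy-2-methyl-5-(prop-1-en-2-yl)cyclohex-2-en-1-one (trans-4-hydroxycarvone) | O=C1C[C@H](C(C)=C)[C@@H](O)C=C1C | intermediate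
6 | 2-bromo-3,3-diethoxyprop-1-ene | C=C(Br)C(OCC)OCC | starting material
7 | chloroacetaldehyde | ClCC=O | starting material
8 | (3,3-diethoxyprop-1-en-2-yl)lithium | [Li]C(=C)C(OCC)OCC | intermediate
9 | (3,3-diethoxyprop-1-en-2-yl)magnesium bromide | Br[Mg]C(=C)C(OCC)OCC | intermediate
10 | bis(bromomagnesium) enolate/alkoxide of the conjugate adduct (C5 vinyl and O6 up, C7 isopropenyl down) | C1(O[Mg]Br)C[C@H](C(C)=C)[C@@H](O[Mg]Br)[C@@H](C(=C)C(OCC)OCC)C=1C | intermediate
11 | chlorohydrin aldol: 2-[(1S)-2-chloro-1-hydroxyethyl] analogue of 12 | O=C1C[C@H](C(C)=C)[C@@H](O)[C@@H](C(=C)C(OCC)OCC)[C@]1(C)[C@H](O)CCl | intermediate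
12 | 3-(3,3-diethoxyprop-1-en-2-yl)-4-hydroxy-2-methyl-2-[(2S)-oxiran-2-yl]-5-(prop-1-en-2-yl)cyclohexan-1-one (2-Me, 3-alkenyl, 4-OH up; oxiranyl, isopropenyl down) | O=C1C[C@H](C(C)=C)[C@@H](O)[C@@H](C(=C)C(OCC)OCC)[C@]1(C)[C@H]1CO1 | intermediate
13 | 4-O-triethylsilyl ether of 12 | O=C1C[C@H](C(C)=C)[C@@H](O[Si](CC)(CC)CC)[C@@H](C(=C)C(OCC)OCC)[C@]1(C)[C@H]1CO1 | intermediate
14 | 13 with the C7 substituent oxidised to 3-hydroxyprop-1-en-2-yl | O=C1C[C@H](C(=C)CO)[C@@H](O[Si](CC)(CC)CC)[C@@H](C(=C)C(OCC)OCC)[C@]1(C)[C@H]1CO1 | intermediate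
15 | 13 with the C7 substituent as 3-oxoprop-1-en-2-yl | O=C1C[C@H](C(=C)C=O)[C@@H](O[Si](CC)(CC)CC)[C@@H](C(=C)C(OCC)OCC)[C@]1(C)[C@H]1CO1 | intermediate
16 | keto acid: 13 with the C7 substituent as 1-carboxyvinyl | O=C1C[C@H](C(=C)C(=O)O)[C@@H](O[Si](CC)(CC)CC)[C@@H](C(=C)C(OCC)OCC)[C@]1(C)[C@H]1CO1 | intermediate
17 | lithium carboxylate of the C8 iodoketone (iodine up, trans to the C7 substituent) | O=C1[C@@H](I)[C@H](C(=C)C(=O)O[Li])[C@@H](O[Si](CC)(CC)CC)[C@@H](C(=C)C(OCC)OCC)[C@]1(C)[C@H]1CO1 | intermediate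
18 | keto lactone: cis-fused α-methylene 8,12-olide with C9 ketone, 6-OTES, C5 acetal-vinyl, C10 methyl and (S)-oxiranyl | O=C1[C@@H]2OC(=O)C(=C)[C@@H]2[C@@H](O[Si](CC)(CC)CC)[C@@H](C(=C)C(OCC)OCC)[C@]1(C)[C@H]1CO1 | intermediate
19 | C9 alcohol of 18 (9-OH down, cis to O8) | O[C@@H]1[C@@H]2OC(=O)C(=C)[C@@H]2[C@@H](O[Si](CC)(CC)CC)[C@@H](C(=C)C(OCC)OCC)[C@]1(C)[C@H]1CO1 | intermediate
20 | C9 methacrylate of 19 | C=C(C)C(=O)O[C@@H]1[C@@H]2OC(=O)C(=C)[C@@H]2[C@@H](O[Si](CC)(CC)CC)[C@@H](C(=C)C(OCC)OCC)[C@]1(C)[C@H]1CO1 | intermediate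
21 | CNP0124638.3, (1S,5R,6S,7R,8R,9S,10R)-1,2-epoxy-6-hydroxy-9-(methacryloyloxy)-3-oxoelema-4(15),11(13)-dien-12,8-olide | C=C(C)C(=O)O[C@@H]1[C@@H]2OC(=O)C(=C)[C@@H]2[C@@H](O)[C@@H](C(=C)C=O)[C@]1(C)[C@H]1CO1 | target

## Step count and risks

Total step count: 10. Longest linear sequence: 10 steps (1 → 21); 6 and 7 are bought.

**Step 1 (with its consequence in step 2).** The sulfenylation may go at C8 (α′) instead of C10. Its facial selectivity rests only on a 1,4-relationship to the isopropenyl group. The allyl sulfide 2 can also undergo a 1,3-shift before oxidation. The fallback sets out from 1 and comes back at 5. Thermodynamic silylation (Me3SiCl, NaI, Et3N, MeCN) gives the linear trimethylsilyl dienol ether F1. Sensitised singlet oxygen (O2, tetraphenylporphyrin, hν, CH2Cl2, −78 °C) adds as a [4+2] dienophile across C9/C6 on the face anti to the adjacent isopropenyl group to give the silyloxy endoperoxide F2. Thiourea in MeOH reduces the O–O bond and the silyl hemiketal collapses to 5. Here the C6 configuration is set by 1,2-induction instead of 1,4-induction.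

**Step 3.** The Grignard reagent may add 1,2 or without alkoxide delivery. The hindered aldolate may revert (retro-aldol) before or during oxirane closure, which would erode C1. The fallback sets out from 5 and comes back at 13. Only the directed conjugate addition with 9 is run, and the enolate and the alkoxide are both trapped (Et3SiCl, Et3N, HMPA) to give the purified bis(triethylsilyl) compound F3. MeLi (THF, 0 °C) cleaves only the enol ether to the regiodefined lithium enolate F4. Aldol with 7 at −78 °C gives the silyl-protected chlorohydrin F5. K2CO3/MeOH closes it to 13, so step 4 is skipped.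

**Step 7.** The α-iodoketone may lose HI toward C7, and LiI may open the oxirane. The fallback sets out from 16 and comes back at 18. Enolate hydroxylation (LiN(SiMe3)2, then 2-(phenylsulfonyl)-3-phenyloxaziridine, THF, −78 °C) gives the α-hydroxy ketone F6 with the hydroxyl trans to the C7 substituent. An intramolecular Mitsunobu lactonisation (PPh3, DIAD, THF, 0 °C) then closes the lactone with inversion at C8 to give 18.

## Further compounds

F1 | step 1 | trimethylsilyl dienol ether of carvone, (S)-trimethyl{[2-methyl-5-(prop-1-en-2-yl)cyclohexa-1,3-dien-1-yl]oxy}silane | C1(O[Si](C)(C)C)C[C@H](C(C)=C)C=CC=1C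
F2 | step 1 | 1-(trimethylsilyloxy)-2,3-dioxabicyclo[2.2.2]oct-5-ene endoperoxide (peroxide bridge anti to isopropenyl) | C[Si](C)(C)O[C@@]1(OO2)C(C)=C[C@H]2[C@@H](C(C)=C)C1
F3 | step 3 | bis(triethylsilyl) conjugate adduct (O6 silyl ether plus C9 silyl enol ether) | C1(O[Si](CC)(CC)CC)C[C@H](C(C)=C)[C@@H](O[Si](CC)(CC)CC)[C@@H](C(=C)C(OCC)OCC)C=1C
F4 | step 3 | lithium enolate of the O6-silylated conjugate adduct | C1(O[Li])C[C@H](C(C)=C)[C@@H](O[Si](CC)(CC)CC)[C@@H](C(=C)C(OCC)OCC)C=1C
F5 | step 3 | O6-triethylsilyl chlorohydrin aldol | O=C1C[C@H](C(C)=C)[C@@H](O[Si](CC)(CC)CC)[C@@H](C(=C)C(OCC)OCC)[C@]1(C)[C@H](O)CCl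
F6 | step 7 | C8 α-hydroxy ketone of 16 (OH up, trans to the C7 substituent) | O=C1[C@@H](O)[C@H](C(=C)C(=O)O)[C@@H](O[Si](CC)(CC)CC)[C@@H](C(=C)C(OCC)OCC)[C@]1(C)[C@H]1CO1
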